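**Plan**

- Retrosynthesis: the ketal and silyl ether come off last; the C4' carbinol and the C5'–C6' epoxide go back to a quinone monoketal; the oxygenated six-membered ring is cut at C5'–C4', C4'–C3' and C6'–C1' (Dötz benzannulation), leaving a C12 alkyne and an isopropenyl carbene.
- Further back: C7=C8 from the 8α-oxygen of the lactone, C3–H from a C3–O bond, C13–O from a C13–Si bond, and C13–Si from a C–H bond of the 4α-methyl of 3β-hydroxysclareolide.
- Forward: rings A and B and the C9–C11–C12 chain are taken from (+)-sclareolide; the oxasilolane ring closes on C13, is opened oxidatively and C3 is deoxygenated; the lactone becomes alkyne and Δ7 alkene; the oxygenated ring is annulated on C12, dearomatised, epoxidised and reduced.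
- Stereochemistry: C5, C9 and C10 come from the chiral pool; C4 from the choice between its two methyls; C5'/C6' from a chiral phase-transfer catalyst; C4' from a CBS catalyst.
- Enabling feature: the decalin (C5, C9, C10) with the C9–C11–C12 chain is that of sclareolide, and the only extra oxygen of ring A sits on the equatorial 4α-methyl C13. This methyl is gauche to an equatorial 3β-oxygen, so a 3β-O–Si tether reaches it through a five-membered ring.

Key step: step 3

Remark on numbering: drimane numbering is used for the decalin (C11 and C12 are the chain on C9, C13 the 4α-methyl); the oxygenated ring is C1' (ketone), C2' (methyl), C3', C4' (carbinol), C5' (= former C12, bears C11), C6'.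
Remark on step 1: a C3-selective cytochrome P450 BM3 variant of the kind described for sclareolide is assumed to be available as an E. coli lysate.
Remark on the name: the target is called Epoxypholamin B as given; the SMILES defines the structure, in which the C4' hydroxyl is trans to the epoxide oxygen.

**Route**

Step 1
Reactants: 1 (+)-sclareolide
Product: 2 3β-hydroxysclareolide
Conditions: P450 BM3 variant (E. coli lysate), NADP+ (cat.), phosphite dehydrogenase, Na2HPO3, air, K2HPO4/KH2PO4 buffer pH 8.0, 25 °C
Reagents that add atoms: dioxygen, O=O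
Why: Enzymatic C–H hydroxylation by an engineered P450 monooxygenase (hydrogen abstraction and oxygen rebound at the heme iron) is established for sclareolide, the binding pocket presenting the C3 methylene so that the equatorial C–H is replaced with retention to give the 3β-alcohol.

Step 2
Reactants: 2 3β-hydroxysclareolide; 3 diethylsilane
Product: 4 3β-(diethylsilyloxy)sclareolide
Conditions: [Ir(cod)OMe]2 (0.05 mol %), THF, 23 °C; volatiles removed, crude used
Reagents that add atoms: none
Why: Iridium-catalysed dehydrogenative silylation of an alcohol with a dihydrosilane stops cleanly at the mono-alkoxy hydrosilane with a secondary alcohol and leaves the lactone untouched at room temperature.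

Step 3
Reactants: 4 3β-(diethylsilyloxy)sclareolide
Product: 5 3β-O,C13-bridged 2,2-diethyl-1,2-oxasilolane of sclareolide
Conditions: [Ir(cod)OMe]2 (1 mol %), 3,4,7,8-tetramethyl-1,10-phenanthroline (2.4 mol %), norbornene (1.2 equiv), THF, 100–120 °C, sealed tube
Reagents that add atoms: none
Why: The Si–H bond adds oxidatively to the phenanthroline-ligated iridium centre (monovalent to trivalent iridium), which anchors the metal at O3; the iridium silyl then cleaves a primary C–H bond of the 4α-methyl group and C–Si reductive elimination follows, the two hydrogens being passed to norbornene. The closest known reaction is the hydroxyl-directed iridium-catalysed γ-C–H silylation of hydridosilyl ethers, which is established on the equatorial C4 methyl of 3β-hydroxy terpenoids. The oxasilolane ring (O3–Si–C13–C4–C3) closes as a five-membered ring by C–Si bond formation from a six-membered iridacycle (Ir, Si, O3, C3, C4, C13), fused trans-diequatorially to ring A. C4 becomes stereogenic with C13 α because only the equatorial methyl is reached: engaging the axial 4β-methyl would push the iridium silyl unit into a 1,3-diaxial clash with the C10 methyl. The selectivity needed is one methyl out of two and primary C–H over the secondary C1–H and tertiary C5–H γ-positions; the short O–Si tether limits the reaction to γ-carbons and the catalyst's preference for primary C–H bonds leaves the 4α-methyl as the only match.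

Step 4
Reactants: 5 oxasilolane
Product: 6 3β,13-dihydroxysclareolide (3β-OH, 4α-CH2OH)
Conditions: H2O2 (30 % aq), KHCO3, THF/MeOH (1:1), 50 °C
Reagents that add atoms: hydrogen peroxide, OO
Why: Tamao–Fleming oxidation of an alkoxy-substituted silane converts the C13–Si bond into C13–OH with retention at carbon and releases O3 as the free alcohol, bicarbonate being too mild to open the lactone.

Step 5
Reactants: 6 3β,13-dihydroxysclareolide
Product: 7 13-O-(tert-butyldiphenylsilyl)-3β-hydroxysclareolide
Conditions: t-BuPh2SiCl (1.1 equiv), imidazole, DMF, 0 → 23 °C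
Reagents that add atoms: tert-butyldiphenylsilyl chloride, CC(C)(C)[Si](Cl)(c1ccccc1)c1ccccc1
Why: Silylation with a bulky chlorosilane is selective for the primary C13 hydroxyl over the secondary 3β-hydroxyl flanked by the quaternary C4, and this silyl ether is chosen because it survives the acid of step 10.

Step 6
Reactants: 7 13-O-silyl-3β-hydroxysclareolide
Product: 8 3-O-(phenoxythiocarbonyl) derivative of 7
Conditions: PhOC(S)Cl, pyridine, DMAP (cat.), CH2Cl2, 23 → 40 °C
Reagents that add atoms: O-phenyl chlorothionoformate, S=C(Cl)Oc1ccccc1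
Why: Thioacylation of a hindered secondary alcohol with phenyl chlorothionoformate under DMAP catalysis is the standard entry to a Barton–McCombie substrate and needs no strong base that could enolise the lactone.

Step 7
Reactants: 8 thionocarbonate
Product: 9 13-(tert-butyldiphenylsilyloxy)sclareolide
Conditions: Bu3SnH, AIBN (cat.), toluene, 110 °C
Reagents that add atoms: none
Why: Barton–McCombie deoxygenation proceeds by stannyl radical addition to sulfur, fragmentation to the secondary C3 radical and hydrogen transfer from the stannane, a sequence well used on 3β-oxygenated terpenoids and harmless to lactone and silyl ether.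

Step 8
Reactants: 9 silyloxy lactone
Product: 10 C12 lactol of 9 (anomer mixture)
Conditions: i-Bu2AlH (1.2 equiv), CH2Cl2, −78 °C; aq potassium sodium tartrate
Reagents that add atoms: none
Why: Partial reduction of a γ-lactone with i-Bu2AlH stops at the lactol because the aluminium hemiacetal is stable at −78 °C, as known for sclareolide itself.

Step 9
Reactants: 10 lactol
Product: 11 8α-hydroxy alkyne (9β-propargyl, C11H2–C12≡CH, 13-O-silyl)
Conditions: dimethyl (1-diazo-2-oxopropyl)phosphonate, K2CO3, MeOH, 0 → 23 °C
Reagents that add atoms: dimethyl (1-diazo-2-oxopropyl)phosphonate, CC(=O)C(=[N+]=[N-])P(=O)(OC)OC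
Why: Seyferth–Gilbert homologation with the Ohira–Bestmann reagent acts on the open hydroxy-aldehyde form of the lactol and, after loss of N2 and 1,2-hydrogen shift in the alkylidene carbene, gives the terminal alkyne with C12 as its substituted carbon.

Step 10
Reactants: 11 8α-hydroxy alkyne
Product: 12 Δ7 enyne (C7=C8, 8-methyl, 9β-propargyl, 13-O-silyl)
Conditions: H2SO4 (0.3 equiv), EtOH, 23 °C, stopped once the exocyclic isomer is consumed
Reagents that add atoms: none
Why: E1 dehydration of the tertiary alcohol gives the trisubstituted ring alkene as in the acid-mediated preparation of Δ7 drimanes, since the exocyclic isomer is re-protonated and funnelled to C7=C8 while loss of the hindered C9–H is slow, and alkyne and silyl ether tolerate the dilute acid.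

Step 11
Reactants: 13 2-bromopropene
Product: 16 pentacarbonyl[methoxy(isopropenyl)carbene]chromium, via isopropenyllithium 14 (not isolated), via lithium acylchromate 15 (not isolated)
Conditions: t-BuLi (2 equiv), THF, −78 °C; Cr(CO)6, −78 → 0 °C; Me3OBF4, CH2Cl2/H2O, 0 °C
Reagents that add atoms: chromium hexacarbonyl, O=C=[Cr](=C=O)(=C=O)(=C=O)(=C=O)=C=O; trimethyloxonium tetrafluoroborate, C[O+](C)C.F[B-](F)(F)F
Why: The Fischer carbene synthesis (halogen–lithium exchange, addition of the alkenyllithium to a CO ligand of zerovalent chromium, O-methylation of the acylate with Meerwein salt) is the standard preparation of this known alkenyl carbene complex.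

Step 12
Reactants: 12 Δ7 enyne; 16 carbene complex
Product: 18 2-(drimenylmethyl)-4-methoxy-5-methylphenol (13-O-silyl), via arene tricarbonylchromium complex 17 (not isolated)
Conditions: THF (0.05 M), 50 °C, argon; then air, MeCN, 23 °C
Reagents that add atoms: none
Why: In the Dötz benzannulation (alkyne insertion, CO insertion to a vinylketene, 6π-electrocyclisation, tautomerisation) a terminal alkyne places its substituted carbon C12 next to the CO-derived phenol carbon, which fixes the para relationship of C11 and the ring methyl, and air then removes the chromium from the electron-rich arene.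

Step 13
Reactants: 18 phenol
Product: 19 quinone monoketal (4'-ketone, 1',1'-dimethoxy, 2'-methyl, 5'-CH2-drimenyl)
Conditions: PhI(OAc)2 (1.1 equiv), MeOH, 0 °C
Reagents that add atoms: methanol, CO
Why: Oxidative dearomatisation of a 4-methoxyphenol with the trivalent iodine reagent in methanol adds methanol at the methoxy-bearing carbon, so the free ketone ends up at C4', the carbon that must become the carbinol, and the ketal at C1'.

Step 14
Reactants: 19 quinone monoketal
Product: 20 5',6'-epoxy ketone (epoxide configuration of the target)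
Conditions: t-BuOOH, N-benzylcinchoninium or N-benzylcinchonidinium chloride (20 mol %, the one that gives the drawn epoxide configuration), NaOH (aq, 0.1 M), toluene, 0 → 23 °C
Reagents that add atoms: tert-butyl hydroperoxide, CC(C)(C)OO
Why: Weitz–Scheffer epoxidation under cinchona phase-transfer catalysis, a known way to desymmetrise quinone monoketals, sends the peroxide anion to the unsubstituted β-carbon C6' and not to the methylated C2', while the chiral ion pair selects the face (the pseudoenantiomeric salts give opposite faces), the two possible products being diastereomers that can be told apart and separated.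

Step 15
Reactants: 20 epoxy ketone
Product: 21 trans-epoxy alcohol (4'-OH anti to the epoxide oxygen, ketal and silyl ether intact)
Conditions: (S)-2-methyl-CBS-oxazaborolidine (1.0 equiv), catecholborane (1.5 equiv), toluene, −78 °C; MeOH, then pH 7 buffer
Reagents that add atoms: none
Why: In the Corey–Bakshi–Shibata reduction the ketone should bind the catalyst anti to the fully substituted epoxide carbon C5' (the large group), so the (S)-catalyst delivers hydride in a 1,2-fashion to the face bearing the epoxide oxygen and sets C4' with the hydroxyl trans to the epoxide, under reagent control instead of the substrate's own bias.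

Step 16
Reactants: 21 silyl-protected epoxy alcohol
Product: 22 epoxy diol dimethyl ketal (free C13–OH)
Conditions: Bu4NF, AcOH (1:1), THF, 23 → 40 °C
Reagents that add atoms: none
Why: Fluoride-mediated cleavage of the silyl ether is driven by Si–F bond formation, and acetic acid buffering keeps the medium too weakly basic for Payne rearrangement of the epoxy alcohol, which would in any case need attack at the fully substituted C5'.

Step 17
Reactants: 22 epoxy diol dimethyl ketal
Product: 23 Epoxypholamin B
Conditions: oxalic acid dihydrate, THF/H2O (3:1), 23 °C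
Reagents that add atoms: water, O
Why: Acid-catalysed hydrolysis of the allylic dimethyl ketal through a conjugated oxocarbenium ion releases the C1' enone under conditions mild enough for the epoxide, the allylic alcohol and the C7=C8 alkene.

**Compound list**

1 | (+)-sclareolide | O=C1C[C@H]3[C@](C)(O1)CC[C@H]4C(C)(C)CCC[C@]34C | starting material
2 | 3β-hydroxysclareolide | O=C1C[C@H]3[C@](C)(O1)CC[C@H]4C(C)(C)[C@@H](O)CC[C@]34C | intermediate
3 | diethylsilane | CC[SiH2]CC | starting material
4 | 3β-(diethylsilyloxy)sclareolide | O=C1C[C@H]3[C@](C)(O1)CC[C@H]4C(C)(C)[C@@H](O[SiH](CC)CC)CC[C@]34C | intermediate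
5 | 3β-O,C13-bridged 2,2-diethyl-1,2-oxasilolane of sclareolide | O=C1C[C@H]3[C@](C)(O1)CC[C@H]4[C@]5(C)C[Si](CC)(CC)O[C@H]5CC[C@]34C | intermediate
6 | 3β,13-dihydroxysclareolide | O=C1C[C@H]3[C@](C)(O1)CC[C@H]4[C@](C)(CO)[C@@H](O)CC[C@]34C | intermediate
7 | 13-O-(tert-butyldiphenylsilyl)-3β-hydroxysclareolide | O=C1C[C@H]3[C@](C)(O1)CC[C@H]4[C@](C)(CO[Si](c5ccccc5)(c6ccccc6)C(C)(C)C)[C@@H](O)CC[C@]34C | intermediate
8 | 3-O-(phenoxythiocarbonyl) derivative of 7 | O=C1C[C@H]3[C@](C)(O1)CC[C@H]4[C@](C)(CO[Si](c5ccccc5)(c6ccccc6)C(C)(C)C)[C@@H](OC(=S)Oc7ccccc7)CC[C@]34C | intermediate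
9 | 13-(tert-butyldiphenylsilyloxy)sclareolide | O=C1C[C@H]3[C@](C)(O1)CC[C@H]4[C@](C)(CO[Si](c5ccccc5)(c6ccccc6)C(C)(C)C)CCC[C@]34C | intermediate
10 | C12 lactol of 9 (anomer mixture) | OC1C[C@H]3[C@](C)(O1)CC[C@H]4[C@](C)(CO[Si](c5ccccc5)(c6ccccc6)C(C)(C)C)CCC[C@]34C | intermediate
11 | 8α-hydroxy-9β-propargyl decalin, 13-O-silyl (hydroxy alkyne) | C#CC[C@H]3[C@](C)(O)CC[C@H]4[C@](C)(CO[Si](c5ccccc5)(c6ccccc6)C(C)(C)C)CCC[C@]34C | intermediate
12 | Δ7 enyne, 13-O-silyl | C#CC[C@H]3C(C)=CC[C@H]4[C@](C)(CO[Si](c5ccccc5)(c6ccccc6)C(C)(C)C)CCC[C@]34C | intermediate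
13 | 2-bromopropene | CC(Br)=C | starting material
14 | isopropenyllithium | [Li]C(C)=C | intermediate
15 | lithium pentacarbonyl(2-methylacryloyl)chromate | [Li+].[O-]C(C(C)=C)=[Cr](=C=O)(=C=O)(=C=O)(=C=O)=C=O | intermediate
16 | pentacarbonyl[methoxy(isopropenyl)carbene]chromium | COC(C(C)=C)=[Cr](=C=O)(=C=O)(=C=O)(=C=O)=C=O | intermediate
17 | tricarbonylchromium η6-complex of phenol 18 (arene–metal bond not drawn) | COc1cc(C[C@H]3C(C)=CC[C@H]4[C@](C)(CO[Si](c5ccccc5)(c6ccccc6)C(C)(C)C)CCC[C@]34C)c(O)cc1C.O=C=[Cr](=C=O)=C=O | intermediate
18 | 2-(drimenylmethyl)-4-methoxy-5-methylphenol, 13-O-silyl | COc1cc(C[C@H]3C(C)=CC[C@H]4[C@](C)(CO[Si](c5ccccc5)(c6ccccc6)C(C)(C)C)CCC[C@]34C)c(O)cc1C | intermediate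
19 | 4,4-dimethoxy-5-methyl-2-(drimenylmethyl)cyclohexa-2,5-dienone, 13-O-silyl | COC1(OC)C=C(C[C@H]3C(C)=CC[C@H]4[C@](C)(CO[Si](c5ccccc5)(c6ccccc6)C(C)(C)C)CCC[C@]34C)C(=O)C=C1C | intermediate
20 | 5',6'-epoxy-4'-ketone dimethyl ketal, 13-O-silyl | CC1=CC(=O)[C@]2(C[C@H]3C(C)=CC[C@H]4[C@](C)(CO[Si](c5ccccc5)(c6ccccc6)C(C)(C)C)CCC[C@]34C)O[C@@H]2C1(OC)OC | intermediate
21 | trans-epoxy alcohol dimethyl ketal, 13-O-silyl | CC1=C[C@@H](O)[C@]2(C[C@H]3C(C)=CC[C@H]4[C@](C)(CO[Si](c5ccccc5)(c6ccccc6)C(C)(C)C)CCC[C@]34C)O[C@@H]2C1(OC)OC | intermediate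
22 | trans-epoxy alcohol dimethyl ketal, free C13–OH | CC1=C[C@@H](O)[C@]2(C[C@H]3C(C)=CC[C@H]4[C@](C)(CO)CCC[C@]34C)O[C@@H]2C1(OC)OC | intermediate
23 | Epoxypholamin B | CC1=C[C@@H](O)[C@]2(C[C@H]3C(C)=CC[C@H]4[C@](C)(CO)CCC[C@]34C)O[C@@H]2C1=O | target

**Step count**

Total: 17 steps. Longest linear sequence: 16 steps (steps 1–10 and 12–17); step 11 is a one-step side branch.

**Steps most likely to fail**

1. Step 14. The chiral ion pair may discriminate poorly between the two faces of this α-branched dienone, so that both epoxide diastereomers form, or the hindered substrate may react sluggishly under phase transfer. The fallback replaces catalyst control by an auxiliary in the ketal. It sets out from 19: exchange of the dimethyl ketal with (2R,4R)-pentane-2,4-diol (PPTS, benzene, 80 °C) should give the C2-symmetric spiroketal dienone F1. Its dioxane chair carries one axial methyl that blocks one face of C6', so Ph3COOH with KN(SiMe3)2 in THF at −35 °C should give the spiroketal epoxy ketone F2 (the antipodal diol reverses the face). Reduction as in step 15 would give the spiroketal trans-epoxy alcohol F3, Bu4NF/AcOH the desilylated spiroketal F4, and aqueous HF in MeCN would then remove the dioxane ketal, rejoining the route at 23.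

2. Step 15. Hydride may be delivered to the wrong face if the substrate's preference for attack anti to the epoxide oxygen outweighs the catalyst, and the borane may also open the epoxide. The fallback accepts the substrate's preference and inverts afterwards. It sets out from 20: Luche reduction (NaBH4, CeCl3·7H2O, MeOH, −78 °C) should give the cis-epoxy alcohol F5. Mitsunobu inversion (4-nitrobenzoic acid, PPh3, diisopropyl azodicarboxylate, toluene, 0 → 23 °C) would give the inverted 4-nitrobenzoate F6, and methanolysis (K2CO3, MeOH, 0 °C) rejoins the route at 21.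

3. Step 10. Proton loss from the C8 cation may be unselective (exocyclic and C8=C9 isomers), or the desired alkene may isomerise further on prolonged acid contact. The fallback builds the alkene position unambiguously. It sets out from 11: SOCl2/pyridine in CH2Cl2 at −78 °C eliminates through the only anti-periplanar hydrogens, those of the methyl group, to the exocyclic alkene F7. Lemieux–Johnson cleavage (OsO4 cat., NaIO4, 2,6-lutidine, dioxane/H2O) leaves the alkyne and gives the C8 ketone F8. Kinetic deprotonation at C7 with LiN(i-Pr)2 (2.2 equiv, the second equivalent parking the alkyne as its acetylide) and trapping with N-(5-chloro-2-pyridyl)triflimide at −78 °C gives the Δ7 enol triflate F9. Coupling with Me2CuLi (THF, −15 °C) installs the C8 methyl and rejoins the route at 12.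

**Further compounds**

F1 | step 14 | (2R,4R)-pentane-2,4-diyl spiroketal dienone | CC1=CC(=O)C(C[C@H]3C(C)=CC[C@H]4[C@](C)(CO[Si](c5ccccc5)(c6ccccc6)C(C)(C)C)CCC[C@]34C)=CC17O[C@H](C)C[C@@H](C)O7
F2 | step 14 | spiroketal 5',6'-epoxy ketone | CC1=CC(=O)[C@]2(C[C@H]3C(C)=CC[C@H]4[C@](C)(CO[Si](c5ccccc5)(c6ccccc6)C(C)(C)C)CCC[C@]34C)O[C@@H]2C17O[C@H](C)C[C@@H](C)O7
F3 | step 14 | spiroketal trans-epoxy alcohol, 13-O-silyl | CC1=C[C@@H](O)[C@]2(C[C@H]3C(C)=CC[C@H]4[C@](C)(CO[Si](c5ccccc5)(c6ccccc6)C(C)(C)C)CCC[C@]34C)O[C@@H]2C17O[C@H](C)C[C@@H](C)O7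
F4 | step 14 | spiroketal trans-epoxy alcohol, free C13–OH | CC1=C[C@@H](O)[C@]2(C[C@H]3C(C)=CC[C@H]4[C@](C)(CO)CCC[C@]34C)O[C@@H]2C17O[C@H](C)C[C@@H](C)O7
F5 | step 15 | cis-epoxy alcohol dimethyl ketal (C4' epimer of 21) | CC1=C[C@H](O)[C@]2(C[C@H]3C(C)=CC[C@H]4[C@](C)(CO[Si](c5ccccc5)(c6ccccc6)C(C)(C)C)CCC[C@]34C)O[C@@H]2C1(OC)OC
F6 | step 15 | 4-nitrobenzoate of 21 | CC1=C[C@@H](OC(=O)c7ccc(cc7)[N+](=O)[O-])[C@]2(C[C@H]3C(C)=CC[C@H]4[C@](C)(CO[Si](c5ccccc5)(c6ccccc6)C(C)(C)C)CCC[C@]34C)O[C@@H]2C1(OC)OC
F7 | step 10 | exocyclic C8-methylene alkyne | C#CC[C@H]3C(=C)CC[C@H]4[C@](C)(CO[Si](c5ccccc5)(c6ccccc6)C(C)(C)C)CCC[C@]34C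
F8 | step 10 | C8 ketone alkyne | C#CC[C@H]3C(=O)CC[C@H]4[C@](C)(CO[Si](c5ccccc5)(c6ccccc6)C(C)(C)C)CCC[C@]34C
F9 | step 10 | Δ7 enol triflate alkyne | C#CC[C@H]3C(OS(=O)(=O)C(F)(F)F)=CC[C@H]4[C@](C)(CO[Si](c5ccccc5)(c6ccccc6)C(C)(C)C)CCC[C@]34C
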